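**Retrosynthetic overview**
1. Last bonds: the C19–O ester (4-acetoxycinnamic acid, then deacetylation) and the C13=C16/C14=C15 diene, made from a C13≡C14 alkyne and ethylene.
2. The C4 quaternary centre (axial CH2OH, equatorial CH3) and the C8=C17 methylene both grow from ketones: C4=O → C4=CHOMe → CHO → methylation → CH2OH; C8=O → methylene through a chiral sulfoximine adduct, which also separates the enantiomers.
3. Key disconnection: ring B by one [4+2] event that forms C5–C6 and C9–C10, from the 2-silyloxydiene C6=C7–C8(OSi)=C9–(side chain) and the C5=C10 bond of 3-methylcyclohex-2-enone (ring A, bought), used as its light-generated strained (E)-isomer so that the decalin is formed trans-fused.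
4. Enabling feature: ring B is a cyclohexane with one sp2 carbon (C8, between C7 and C9), fused to ring A across C5–C10 with C10–CH3 anti to C5–H; C4, next to C5, can be a carbonyl group during the cycloaddition, where it activates C5=C10, makes C10 the electrophilic end, and later becomes the quaternary C4.
5. Ring order: ring A preformed → ring B (step 5); side-chain diene and ester last.

Key step: step 5

Remark on the chemistry: positions are given in labdane numbering (C1–C20; the target is the (4R,5S,9R,10S) ester, ent-labdane series), and racemates, marked (±), are written with the SMILES of the enantiomer that is carried on.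

**Route**

Step 1
Reactants: 1 5-chloropent-1-yne
Product: 3 (5-chloropent-1-yn-1-yl)tri(propan-2-yl)silane, via lithium acetylide 2 (not isolated)
Conditions: n-BuLi, THF, −78 °C; then i-Pr3SiOTf, −78 °C → rt
Reagents that add atoms: triisopropylsilyl trifluoromethanesulfonate, CC(C)[Si](OS(=O)(=O)C(F)(F)F)(C(C)C)C(C)C
Why: Deprotonation of the only acidic C–H and C-silylation of the lithium acetylide (acetylide silylation) give an alkyne mask that withstands the bases and the buffered fluoride used later, while the primary chloride is inert at low temperature.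

Step 2
Reactants: 3 (5-chloropent-1-yn-1-yl)tri(propan-2-yl)silane; 4 prop-2-enal (acrolein)
Product: 6 (±)-8-[tri(propan-2-yl)silyl]oct-1-en-7-yn-3-ol, via Grignard reagent 5 (not isolated)
Conditions: Mg, I2 (cat.), THF, reflux; then 4, −78 → 0 °C; aq. NH4Cl
Reagents that add atoms: none
Why: Grignard formation from the primary chloride and 1,2-addition to acrolein (Grignard addition) give the allylic alcohol, whose racemic carbinol centre is removed in step 3.

Step 3
Reactants: 6 (±)-8-[tri(propan-2-yl)silyl]oct-1-en-7-yn-3-ol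
Product: 7 8-[tri(propan-2-yl)silyl]oct-1-en-7-yn-3-one
Conditions: Dess–Martin periodinane, CH2Cl2, 0 °C → rt
Reagents that add atoms: none
Why: Dess–Martin oxidation converts the secondary allylic alcohol into the vinyl ketone under near-neutral conditions that spare the enone and the silylalkyne.

Step 4
Reactants: 7 8-[tri(propan-2-yl)silyl]oct-1-en-7-yn-3-one
Product: 8 tert-butyl(dimethyl)({(3Z)-8-[tri(propan-2-yl)silyl]octa-1,3-dien-7-yn-3-yl}oxy)silane
Conditions: TBSOTf, Et3N, CH2Cl2, −78 → 0 °C
Reagents that add atoms: tert-butyldimethylsilyl trifluoromethanesulfonate, CC(C)(C)[Si](C)(C)OS(=O)(=O)C(F)(F)F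
Why: Soft enolisation of the vinyl ketone at its only α-CH2 and O-silylation (silyl enol ether formation) give the 2-silyloxy-1,3-diene, the (Z)-enol ether with the chain anti to the vinyl group being the usual outcome and the geometry that can reach the s-cis conformation.

Step 5
Reactants: 8 tert-butyl(dimethyl)({(3Z)-8-[tri(propan-2-yl)silyl]octa-1,3-dien-7-yn-3-yl}oxy)silane; 9 3-methylcyclohex-2-en-1-one
Product: 11 (±)-trans-6-(tert-butyldimethylsilyloxy)-4a-methyl-5-{4-[tri(propan-2-yl)silyl]but-3-yn-1-yl}-3,4,4a,5,8,8a-hexahydronaphthalen-1(2H)-one, via (E)-3-methylcyclohex-2-en-1-one 10 (not isolated)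
Conditions: hν (λ = 350 nm), degassed CH2Cl2 (0.05 M in 9), −40 °C, 8 (3 equiv, excess recovered)
Reagents that add atoms: none
Why: Proposed new method: n→π* excitation of 9 and intersystem crossing twist the C5=C10 bond (product numbering) and should deliver the strained (E)-enone 10, which is trapped before it relaxes by the electron-rich diene 8 in a thermal suprafacial [4+2] cycloaddition that closes ring B as a six-membered carbocycle through the two new bonds C5–C6 and C9–C10 (the twisted triplet may add stepwise but leads to the same bonds). The closest known reaction type is the Diels–Alder trapping of photochemically generated trans-cycloalkenones (cyclohept-2-enone, cyclooct-2-enone) and of trans-1-acetylcyclohexene by dienes, which gives trans-fused adducts; the extension to a β-methylcyclohexenone and an acyclic 1,2-disubstituted 2-silyloxydiene is what is new. The trans ring fusion (C10–CH3 anti to C5–H) is controlled by the (E)-geometry of the dienophile, whose ring carbons C1 and C4 are trans on C10=C5 and stay so in a suprafacial addition. The regiochemistry is controlled by polarity: the diene terminus C9, next to the silyloxy-bearing C8, is the nucleophilic end and should bond to the enone β-carbon C10, so that C6 goes to C5, and the strain of 10 should pay for the quaternary centre that a thermal reaction of a β,β-disubstituted enone forms only under strong Lewis acid activation. The C9 configuration (side chain cis to the C10 methyl) is expected from the orientation with the carbonyl group under the diene, and a C9 epimer is not lost because C9 can be equilibrated next to the C8 ketone in step 7. Since 9 is achiral the adduct is racemic, and the enantiomers are separated in step 8 in the course of the methylenation.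

Step 6
Reactants: 11 (±)-trans-fused adduct (C4 ketone, C7=C8 silyl enol ether)
Product: 12 (±)-tert-butyl{[5-(methoxymethylidene)-8a-methyl-1-{4-[tri(propan-2-yl)silyl]but-3-yn-1-yl}-1,4,4a,5,6,7,8,8a-octahydronaphthalen-2-yl]oxy}dimethylsilane (C4=CH–OCH3, E/Z mixture)
Conditions: MeOCH2PPh3Cl, KN(SiMe3)2, THF, 0 °C → rt
Reagents that add atoms: (methoxymethyl)triphenylphosphonium chloride, COC[P+](c1ccccc1)(c1ccccc1)c1ccccc1.[Cl-]
Why: Wittig methoxymethylenation of the only free carbonyl group (the C8 oxygen is masked as the silyl enol ether) adds the future C19 and at the same time removes the acidity of C5–H, so the trans ring fusion can no longer epimerise.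

Step 7
Reactants: 12 (±)-C4 methoxymethylidene silyl enol ether
Product: 13 (±)-5-(methoxymethylidene)-8a-methyl-1-{4-[tri(propan-2-yl)silyl]but-3-yn-1-yl}octahydronaphthalen-2(1H)-one (C8 ketone)
Conditions: Bu4NF, AcOH, THF, 0 °C
Reagents that add atoms: none
Why: Buffered fluoride cleaves the O–Si bond of the silyl enol ether much faster than the C–Si bond of the triisopropylsilylalkyne and leaves the methyl enol ether alone, and protonation at C7 unveils the C8 ketone without touching C9 (a C9 epimer carried over from step 5 can be moved to the equatorial side chain at this stage with NaOMe in MeOH).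

Step 8
Reactants: 13 (±)-C8 ketone
Product: 14 β-hydroxysulfoximine, single diastereomer: 5-(methoxymethylidene)-8a-methyl-2-{[(S)-N-methyl-S-phenylsulfonimidoyl]methyl}-1-{4-[tri(propan-2-yl)silyl]but-3-yn-1-yl}decahydronaphthalen-2-ol (C8–OH axial, cis to the C10 methyl; C5, C9, C10 as in the target)
Conditions: (S)-PhS(O)(=NMe)CH3, n-BuLi, THF, 0 °C; then 13, −78 °C; aq. NH4Cl; chromatographic separation of the diastereomers
Reagents that add atoms: (S)-N,S-dimethyl-S-phenylsulfoximine, C[S@@](=O)(=NC)c1ccccc1
Why: 1,2-Addition of the lithiated enantiopure sulfoximine to the racemic ketone (sulfoximine-based resolution of ketones) gives one diastereomeric β-hydroxysulfoximine from each enantiomer of 13, attack being expected from the equatorial direction away from the axial C10 methyl, and the separable adduct of the enantiomer with the target configuration (to be assigned by crystallography) is carried on, so at most half of the material passes this step.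

Step 9
Reactants: 14 β-hydroxysulfoximine
Product: 15 tri(propan-2-yl){4-[5-(methoxymethylidene)-8a-methyl-2-methylidenedecahydronaphthalen-1-yl]but-1-yn-1-yl}silane (single enantiomer; trans-fused; side chain cis to the C10 methyl)
Conditions: Al(Hg) (aluminium amalgam), THF/H2O/AcOH, rt
Reagents that add atoms: none
Why: Reductive elimination of the β-hydroxysulfoximine cleaves the C–S bond and expels the hydroxyl group to give the exocyclic C8=C17 methylene without enolising C9, so resolution and methylenation together cost one step more than a Wittig reaction.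

Step 10
Reactants: 15 methylene methyl enol ether
Product: 16 4a-methyl-6-methylidene-5-{4-[tri(propan-2-yl)silyl]but-3-yn-1-yl}decahydronaphthalene-1-carbaldehyde (mixture of C4 epimers)
Conditions: TsOH·H2O (cat.), acetone/H2O, rt
Reagents that add atoms: water, O
Why: Acid-catalysed enol ether hydrolysis releases the C4 carbaldehyde as an epimer mixture that converges on one enolate in step 11, under conditions mild enough not to migrate the exocyclic alkene.

Step 11
Reactants: 16 C4 carbaldehyde
Product: 18 (1R,4aS,5R,8aS)-1,4a-dimethyl-6-methylidene-5-{4-[tri(propan-2-yl)silyl]but-3-yn-1-yl}decahydronaphthalene-1-carbaldehyde, via potassium enolate 17 (not isolated)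
Conditions: KOtBu, THF/t-BuOH, 0 °C; then MeI, 0 °C → rt
Reagents that add atoms: iodomethane, CI
Why: C-Methylation of the exocyclic aldehyde enolate (enolate alkylation) creates the C4 quaternary centre, the electrophile approaching from the equatorial face away from the axial C10 methyl so that the new methyl is equatorial and the formyl group (C19) axial, cis to the C10 methyl as in the target.

Step 12
Reactants: 18 quaternary aldehyde
Product: 19 [(1R,4aS,5R,8aS)-1,4a-dimethyl-6-methylidene-5-{4-[tri(propan-2-yl)silyl]but-3-yn-1-yl}decahydronaphthalen-1-yl]methanol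
Conditions: NaBH4, MeOH, 0 °C
Reagents that add atoms: none
Why: Borohydride reduction of the neopentyl aldehyde gives the C19 primary alcohol without forming a stereocentre or touching the alkene and the silylalkyne.

Step 13
Reactants: 19 silylalkyne alcohol
Product: 20 [(1R,4aS,5R,8aS)-5-(but-3-yn-1-yl)-1,4a-dimethyl-6-methylidenedecahydronaphthalen-1-yl]methanol
Conditions: Bu4NF, THF, rt
Reagents that add atoms: none
Why: Fluoride-induced protodesilylation frees the terminal alkyne needed for the diene synthesis, the alcohol and the exocyclic alkene being inert.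

Step 14
Reactants: 20 terminal alkyne alcohol
Product: 21 [(1R,4aS,5R,8aS)-1,4a-dimethyl-6-methylidene-5-(3-methylidenepent-4-en-1-yl)decahydronaphthalen-1-yl]methanol (ent-labda-8(17),13(16),14-trien-19-ol)
Conditions: ethylene (1 atm), second-generation Grubbs catalyst RuCl2(=CHPh)(PCy3)(H2IMes) (5 mol%), CH2Cl2, rt
Reagents that add atoms: ethylene, C=C
Why: Cross enyne metathesis of the terminal alkyne with ethylene turns C13≡C14 into the 2-substituted buta-1,3-diene (C13=C16, C14=C15) in one step, and the hindered 1,1-disubstituted C8=C17 alkene is expected to stay out of the cycle under an ethylene atmosphere.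

Step 15
Reactants: 21 trienol; 22 (2E)-3-[4-(acetyloxy)phenyl]prop-2-enoic acid
Product: 23 [(1R,4aS,5R,8aS)-1,4a-dimethyl-6-methylidene-5-(3-methylidenepent-4-en-1-yl)decahydronaphthalen-1-yl]methyl (2E)-3-[4-(acetyloxy)phenyl]prop-2-enoate
Conditions: EDC·HCl, DMAP (cat.), CH2Cl2, rt
Reagents that add atoms: none
Why: Steglich esterification acylates the primary neopentyl alcohol with the O-acetyl-protected (E)-p-coumaric acid, the phenol being masked to prevent self-condensation and the (E)-alkene coming unchanged from the acid.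

Step 16
Reactants: 23 acetyl-protected ester
Product: 24 [(1R,4aS,5R,8aS)-1,4a-dimethyl-6-methylidene-5-(3-methylidenepent-4-en-1-yl)decahydronaphthalen-1-yl]methyl (2E)-3-(4-hydroxyphenyl)prop-2-enoate (CNP0131099.1)
Conditions: NH4OAc, MeOH/H2O (4:1), rt
Reagents that add atoms: none
Why: Mild solvolysis cleaves the aryl acetate, whose phenoxide is a far better leaving group than the hindered neopentyl alkoxide of the cinnamate, and releases the target without isomerising any alkene.

**Compound list**
1 | 5-chloropent-1-yne | C#CCCCCl | starting material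
2 | lithium 5-chloropent-1-yn-1-ide | [Li]C#CCCCCl | intermediate
3 | (5-chloropent-1-yn-1-yl)tri(propan-2-yl)silane | ClCCCC#C[Si](C(C)C)(C(C)C)C(C)C | intermediate
4 | prop-2-enal (acrolein) | C=CC=O | starting material
5 | {5-[tri(propan-2-yl)silyl]pent-4-yn-1-yl}magnesium chloride | Cl[Mg]CCCC#C[Si](C(C)C)(C(C)C)C(C)C | intermediate
6 | (±)-8-[tri(propan-2-yl)silyl]oct-1-en-7-yn-3-ol | C=CC(O)CCCC#C[Si](C(C)C)(C(C)C)C(C)C | intermediate
7 | 8-[tri(propan-2-yl)silyl]oct-1-en-7-yn-3-one | C=CC(=O)CCCC#C[Si](C(C)C)(C(C)C)C(C)C | intermediate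
8 | tert-butyl(dimethyl)({(3Z)-8-[tri(propan-2-yl)silyl]octa-1,3-dien-7-yn-3-yl}oxy)silane | C=C/C(O[Si](C)(C)C(C)(C)C)=C/CCC#C[Si](C(C)C)(C(C)C)C(C)C | intermediate
9 | 3-methylcyclohex-2-en-1-one | CC1=CC(=O)CCC1 | starting material
10 | (E)-3-methylcyclohex-2-en-1-one (ring-trans isomer of 9) | C/C1=C\C(=O)CCC1 | intermediate
11 | (±)-trans-6-(tert-butyldimethylsilyloxy)-4a-methyl-5-{4-[tri(propan-2-yl)silyl]but-3-yn-1-yl}-3,4,4a,5,8,8a-hexahydronaphthalen-1(2H)-one (C10 methyl anti to C5–H; side chain cis to C10 methyl) | CC(C)[Si](C(C)C)(C(C)C)C#CCC[C@@H]1C(O[Si](C)(C)C(C)(C)C)=CC[C@@H]2C(=O)CCC[C@@]12C | intermediate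
12 | (±)-tert-butyl{[5-(methoxymethylidene)-8a-methyl-1-{4-[tri(propan-2-yl)silyl]but-3-yn-1-yl}-1,4,4a,5,6,7,8,8a-octahydronaphthalen-2-yl]oxy}dimethylsilane (ring stereochemistry as 11; enol ether E/Z mixture) | CC(C)[Si](C(C)C)(C(C)C)C#CCC[C@@H]1C(O[Si](C)(C)C(C)(C)C)=CC[C@@H]2C(=COC)CCC[C@@]12C | intermediate
13 | (±)-5-(methoxymethylidene)-8a-methyl-1-{4-[tri(propan-2-yl)silyl]but-3-yn-1-yl}octahydronaphthalen-2(1H)-one (ring stereochemistry as 11) | CC(C)[Si](C(C)C)(C(C)C)C#CCC[C@@H]1C(=O)CC[C@@H]2C(=COC)CCC[C@@]12C | intermediate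
14 | 5-(methoxymethylidene)-8a-methyl-2-{[(S)-N-methyl-S-phenylsulfonimidoyl]methyl}-1-{4-[tri(propan-2-yl)silyl]but-3-yn-1-yl}decahydronaphthalen-2-ol (single diastereomer; C8–OH axial, cis to C10 methyl) | CC(C)[Si](C(C)C)(C(C)C)C#CCC[C@@H]1[C@@](O)(C[S@@](=O)(=NC)c3ccccc3)CC[C@@H]2C(=COC)CCC[C@@]12C | intermediate
15 | tri(propan-2-yl){4-[5-(methoxymethylidene)-8a-methyl-2-methylidenedecahydronaphthalen-1-yl]but-1-yn-1-yl}silane (single enantiomer; trans-fused; side chain cis to C10 methyl) | CC(C)[Si](C(C)C)(C(C)C)C#CCC[C@@H]1C(=C)CC[C@@H]2C(=COC)CCC[C@@]12C | intermediate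
16 | 4a-methyl-6-methylidene-5-{4-[tri(propan-2-yl)silyl]but-3-yn-1-yl}decahydronaphthalene-1-carbaldehyde (C4 epimers; C5, C9, C10 as in target) | CC(C)[Si](C(C)C)(C(C)C)C#CCC[C@@H]1C(=C)CC[C@@H]2C(C=O)CCC[C@@]12C | intermediate
17 | potassium enolate of 16 | CC(C)[Si](C(C)C)(C(C)C)C#CCC[C@@H]1C(=C)CC[C@@H]2C(=C[O-])CCC[C@@]12C.[K+] | intermediate
18 | (1R,4aS,5R,8aS)-1,4a-dimethyl-6-methylidene-5-{4-[tri(propan-2-yl)silyl]but-3-yn-1-yl}decahydronaphthalene-1-carbaldehyde | CC(C)[Si](C(C)C)(C(C)C)C#CCC[C@@H]1C(=C)CC[C@@H]2[C@](C)(C=O)CCC[C@@]12C | intermediate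
19 | [(1R,4aS,5R,8aS)-1,4a-dimethyl-6-methylidene-5-{4-[tri(propan-2-yl)silyl]but-3-yn-1-yl}decahydronaphthalen-1-yl]methanol | CC(C)[Si](C(C)C)(C(C)C)C#CCC[C@@H]1C(=C)CC[C@@H]2[C@](C)(CO)CCC[C@@]12C | intermediate
20 | [(1R,4aS,5R,8aS)-5-(but-3-yn-1-yl)-1,4a-dimethyl-6-methylidenedecahydronaphthalen-1-yl]methanol | C#CCC[C@@H]1C(=C)CC[C@@H]2[C@](C)(CO)CCC[C@@]12C | intermediate
21 | [(1R,4aS,5R,8aS)-1,4a-dimethyl-6-methylidene-5-(3-methylidenepent-4-en-1-yl)decahydronaphthalen-1-yl]methanol | C=CC(=C)CC[C@@H]1C(=C)CC[C@@H]2[C@](C)(CO)CCC[C@@]12C | intermediate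
22 | (2E)-3-[4-(acetyloxy)phenyl]prop-2-enoic acid | CC(=O)Oc1ccc(/C=C/C(=O)O)cc1 | starting material
23 | [(1R,4aS,5R,8aS)-1,4a-dimethyl-6-methylidene-5-(3-methylidenepent-4-en-1-yl)decahydronaphthalen-1-yl]methyl (2E)-3-[4-(acetyloxy)phenyl]prop-2-enoate | C=CC(=C)CC[C@@H]1C(=C)CC[C@@H]2[C@](C)(COC(=O)/C=C/c3ccc(OC(C)=O)cc3)CCC[C@@]12C | intermediate
24 | [(1R,4aS,5R,8aS)-1,4a-dimethyl-6-methylidene-5-(3-methylidenepent-4-en-1-yl)decahydronaphthalen-1-yl]methyl (2E)-3-(4-hydroxyphenyl)prop-2-enoate | C=CC(=C)CC[C@@H]1C(=C)CC[C@@H]2[C@](C)(COC(=O)/C=C/c3ccc(O)cc3)CCC[C@@]12C | target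

**Step count and risks**

Total steps: 16. Longest linear sequence: 16 steps (1 → 24); 4, 9 and 22 are bought and enter directly.

Steps most likely to fail:

1. Step 5 (proposed new method). The twisted enone may be intercepted at the triplet stage (stepwise [2+2] addition to vinylcyclobutanes, energy transfer to the diene) or relax before the diene traps it, and the facial orientation at C9 may be unselective. The fallback sets out from 8 and 9 and uses known chemistry. A Lewis-acid-promoted thermal Diels–Alder reaction of the hindered enone with the 2-silyloxydiene (AlBr3/AlMe3 10:1, toluene/CH2Cl2, −20 °C) forms the same two bonds on the (Z)-enone and should give the cis-fused endo adduct F1, with the side chain anti to the C10 methyl. Epimerisation at C5 through the C4 enolate (DBU, toluene, 60 °C; cis isomer recycled) gives the trans-fused C9 epimer of 11, F2. Methoxymethylenation as in step 6 gives the C9 epimer of 12, F3. Desilylation as in step 7 gives the C9 epimer of 13, F4, which is equilibrated at C9 with NaOMe in MeOH, and the sequence comes back to the route at 13.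

2. Step 8. The basic reagent may enolise the hindered C8 ketone instead of adding, or the diastereomers may not separate. The fallback sets out from 11 and moves the resolution to the unhindered C4 ketone. Addition of the same lithiated (S)-sulfoximine gives diastereomeric adducts; the C4 β-hydroxysulfoximine of the needed enantiomer, F5, is separated and thermolysed (toluene, 110 °C, retro-addition) to the single enantiomer of 11, F6. Steps 6 and 7 then give the single enantiomer of 12, F7, and the single enantiomer of 13, F8. A Wittig methylenation of F8 (Ph3PCH3Br, KN(SiMe3)2, THF) comes back to the route at 15.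

3. Step 14. Ring-closing enyne metathesis onto the C8=C17 alkene or oligomerisation of the new diene may compete with the cross reaction. The fallback sets out from 20. Hydrostannation with Bu3SnH under Mo(CO)3(CNtBu)3 catalysis, which places tin on the internal alkyne carbon, gives the α-stannyl alkene F9. Stille coupling of F9 with vinyl bromide (Pd(PPh3)4, DMF, 60 °C) comes back to the route at 21.

Further compounds
F1 | step 5 | (±)-cis-fused adduct: C9 and C5 epimer of 11 (C5–H cis to C10 methyl; side chain anti to C10 methyl) | CC(C)[Si](C(C)C)(C(C)C)C#CCC[C@H]1C(O[Si](C)(C)C(C)(C)C)=CC[C@H]2C(=O)CCC[C@@]12C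
F2 | step 5 | (±)-trans-fused C9 epimer of 11 | CC(C)[Si](C(C)C)(C(C)C)C#CCC[C@H]1C(O[Si](C)(C)C(C)(C)C)=CC[C@@H]2C(=O)CCC[C@@]12C
F3 | step 5 | (±)-C9 epimer of 12 | CC(C)[Si](C(C)C)(C(C)C)C#CCC[C@H]1C(O[Si](C)(C)C(C)(C)C)=CC[C@@H]2C(=COC)CCC[C@@]12C
F4 | step 5 | (±)-C9 epimer of 13 | CC(C)[Si](C(C)C)(C(C)C)C#CCC[C@H]1C(=O)CC[C@@H]2C(=COC)CCC[C@@]12C
F5 | step 8 | C4 β-hydroxysulfoximine of 11, single diastereomer (C4–OH axial, cis to C10 methyl; (S)-sulfur) | CC(C)[Si](C(C)C)(C(C)C)C#CCC[C@@H]1C(O[Si](C)(C)C(C)(C)C)=CC[C@@H]2[C@@](O)(C[S@@](=O)(=NC)c3ccccc3)CCC[C@@]12C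
F6 | step 8 | single enantiomer of 11 | CC(C)[Si](C(C)C)(C(C)C)C#CCC[C@@H]1C(O[Si](C)(C)C(C)(C)C)=CC[C@@H]2C(=O)CCC[C@@]12C
F7 | step 8 | single enantiomer of 12 | CC(C)[Si](C(C)C)(C(C)C)C#CCC[C@@H]1C(O[Si](C)(C)C(C)(C)C)=CC[C@@H]2C(=COC)CCC[C@@]12C
F8 | step 8 | single enantiomer of 13 | CC(C)[Si](C(C)C)(C(C)C)C#CCC[C@@H]1C(=O)CC[C@@H]2C(=COC)CCC[C@@]12C
F9 | step 14 | [(1R,4aS,5R,8aS)-1,4a-dimethyl-6-methylidene-5-[3-(tributylstannyl)but-3-en-1-yl]decahydronaphthalen-1-yl]methanol | C=C([Sn](CCCC)(CCCC)CCCC)CC[C@@H]1C(=C)CC[C@@H]2[C@](C)(CO)CCC[C@@]12C
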